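**Plan**

- Retrosynthesis: the triisopropylsilyl ether is cut first, then, in one operation, the two ring A bonds C6–O (diaryl ether) and C1–C (ester carbon). This leaves 3-prenyloxybenzyne (from silyl triflate 7) and the ring B aryl methyl carbonate 19.
- Enabling feature: on ring A the ester carbon (on C1) and the ether oxygen (on C6) sit on neighbouring ring carbons, and C1 is flanked on its other side by the prenyloxy-bearing C2. This is the pattern left when a nucleophile and an acyl group add across a 3-alkoxybenzyne.
- Ring B: carbonate from the phenol; CH2OH carbon by ortho-formylation; phenolic oxygen by Dakin oxidation of the formyl group of 8; prenyl groups by O-alkylation and Stille coupling. Ring A: 2-bromoresorcinol, O-prenylation, retro-Brook/triflation.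
- Forward: both benzene rings are bought and no ring is formed; the two arenes are joined in step 11 and desilylation ends the route.
- Stereochemistry: none; the target has no stereocentre and each alkene carries two identical methyl groups.

Key step: step 11

Remark: prenyl stands for 3-methylbut-2-en-1-yl throughout. Ring A is the benzoate ring (C1 ester, C2 prenyloxy, C6 aryloxy); ring B carries the diaryl ether oxygen on C1, prenyloxy on C2, methoxy on C4, prenyl on C5 and the hydroxymethyl group on C6. Compounds 8, 10 and 14 are taken as catalogue chemicals. A primary triisopropylsilyl ether is assumed to survive KF/18-crown-6 in THF at 0 °C to room temperature, which is why it is chosen as the protecting group.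

**Ring A: aryne precursor**

Step 1
Reactants: 1 2-bromoresorcinol (in excess), 2 prenyl bromide
Product: 3 2-bromo-3-(prenyloxy)phenol
Conditions: K2CO3, acetone, rt
Reagents that add atoms: prenyl bromide (2), CC(C)=CCBr
Why: Williamson mono-O-alkylation of a symmetrical diol, run with the diol in excess so that the mono-ether should dominate and unreacted 1 can be recovered.

Step 2
Reactants: 3 2-bromo-3-(prenyloxy)phenol
Product: 4 [2-bromo-3-(prenyloxy)phenoxy]trimethylsilane
Conditions: HN(SiMe3)2, THF, 70 °C
Reagents that add atoms: hexamethyldisilazane, C[Si](C)(C)N[Si](C)(C)C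
Why: O-silylation of a phenol with hexamethyldisilazane, the usual first stage in the preparation of ortho-silylaryl triflates from ortho-bromophenols.

Step 3
Reactants: 4 [2-bromo-3-(prenyloxy)phenoxy]trimethylsilane
Product: 7 3-(prenyloxy)-2-(trimethylsilyl)phenyl trifluoromethanesulfonate, via aryllithium 5 (not isolated), via lithium aryloxide 6 (not isolated)
Conditions: n-BuLi, THF, −100 → −80 °C; then Tf2O, −100 → −80 °C
Reagents that add atoms: triflic anhydride, O=S(=O)(OS(=O)(=O)C(F)(F)F)C(F)(F)F
Why: Bromine–lithium exchange followed by retro-Brook (oxygen-to-carbon 1,3-silyl) migration and O-triflation of the resulting aryloxide, the standard sequence to Kobayashi aryne precursors; exchange at low temperature should outrun any deprotonation of the prenyl ether.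

**Ring B: aryl methyl carbonate**

Step 4
Reactants: 8 5-bromo-2-hydroxy-4-methoxybenzaldehyde, 2 prenyl bromide
Product: 9 5-bromo-4-methoxy-2-(prenyloxy)benzaldehyde
Conditions: K2CO3, DMF, rt
Reagents that add atoms: prenyl bromide (2), CC(C)=CCBr
Why: Williamson O-alkylation of a salicylaldehyde-type phenol; this fixes the prenyl ether on the oxygen that becomes ring B C2–O before the second oxygen exists.

Step 5
Reactants: 9 5-bromo-4-methoxy-2-(prenyloxy)benzaldehyde, 10 tributyl(prenyl)stannane
Product: 11 4-methoxy-5-prenyl-2-(prenyloxy)benzaldehyde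
Conditions: Pd(PPh3)4 (cat.), DMF, 100 °C
Reagents that add atoms: tributyl(3-methylbut-2-en-1-yl)stannane (10), CCCC[Sn](CCCC)(CCCC)CC=C(C)C
Why: Stille coupling of an aryl bromide activated by the para-formyl group, with transfer of the allylic group at the tin-bearing carbon expected to give the linear prenyl arene.

Step 6
Reactants: 11 4-methoxy-5-prenyl-2-(prenyloxy)benzaldehyde
Product: 13 4-methoxy-5-prenyl-2-(prenyloxy)phenol, via aryl formate 12 (not isolated)
Conditions: 30% aq H2O2, H2SO4 (cat.), MeOH, 0 °C → rt
Reagents that add atoms: hydrogen peroxide, OO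
Why: Acid-catalysed Dakin oxidation (Baeyer–Villiger-type aryl migration in the hydroperoxide adduct of an ortho,para-dialkoxybenzaldehyde) with in situ methanolysis of the formate; hydrogen peroxide without a peracid should leave the trisubstituted alkenes untouched.

Step 7
Reactants: 13 4-methoxy-5-prenyl-2-(prenyloxy)phenol, 14 paraformaldehyde
Product: 15 2-hydroxy-5-methoxy-6-prenyl-3-(prenyloxy)benzaldehyde
Conditions: MgCl2, Et3N, (CH2O)n, MeCN, reflux
Reagents that add atoms: paraformaldehyde (14), C=O
Why: Casiraghi–Skattebøl ortho-formylation through the magnesium phenoxide, which can only reach the single free ortho position (ring B C6), the other being occupied by the prenyloxy group.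

Step 8
Reactants: 15 2-hydroxy-5-methoxy-6-prenyl-3-(prenyloxy)benzaldehyde
Product: 16 2-(hydroxymethyl)-4-methoxy-3-prenyl-6-(prenyloxy)phenol
Conditions: NaBH4, MeOH/THF, 0 °C
Reagents that add atoms: none
Why: Borohydride reduction of an aryl aldehyde to the benzylic alcohol, kept cold and base-washed to avoid ortho-quinone methide formation from the electron-rich product.

Step 9
Reactants: 16 2-(hydroxymethyl)-4-methoxy-3-prenyl-6-(prenyloxy)phenol
Product: 17 2-{[(triisopropylsilyl)oxy]methyl}-4-methoxy-3-prenyl-6-(prenyloxy)phenol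
Conditions: i-Pr3SiCl (1.05 equiv), imidazole, CH2Cl2, 0 °C → rt
Reagents that add atoms: chlorotriisopropylsilane, CC(C)[Si](Cl)(C(C)C)C(C)C
Why: Silyl chloride/imidazole silylation, in which the primary benzylic hydroxyl should react ahead of the doubly ortho-substituted, hydrogen-bonded phenol, as in the known mono-silylation of 2-hydroxybenzyl alcohols.

Step 10
Reactants: 17 2-{[(triisopropylsilyl)oxy]methyl}-4-methoxy-3-prenyl-6-(prenyloxy)phenol, 18 methyl chloroformate
Product: 19 methyl 2-{[(triisopropylsilyl)oxy]methyl}-4-methoxy-3-prenyl-6-(prenyloxy)phenyl carbonate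
Conditions: ClCO2Me, Et3N, DMAP (cat.), CH2Cl2, 0 °C
Reagents that add atoms: methyl chloroformate (18), COC(=O)Cl
Why: O-acylation of a phenol with a chloroformate under nucleophilic catalysis, which the small electrophile should achieve even at the hindered oxygen.

**Union and end game**

Step 11
Reactants: 19 methyl 2-{[(triisopropylsilyl)oxy]methyl}-4-methoxy-3-prenyl-6-(prenyloxy)phenyl carbonate, 7 3-(prenyloxy)-2-(trimethylsilyl)phenyl trifluoromethanesulfonate
Product: 23 methyl 2-[2-{[(triisopropylsilyl)oxy]methyl}-4-methoxy-3-prenyl-6-(prenyloxy)phenoxy]-6-(prenyloxy)benzoate, via 3-prenyloxybenzyne 20 (not isolated), via potassium aryloxide 21 (not isolated), via aryl anion 22 (not isolated)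
Conditions: KF, 18-crown-6, potassium aryloxide 21 (10 mol%, from 17 and KH), THF (0.4 M in 19), 0 °C → rt, 7 (1.5 equiv) added slowly
Reagents that add atoms: none
Why: Proposed new method: fluoride removes the trimethylsilyl group of 7 and triflate departs to give aryne 20, aryloxide 21 adds to the aryne carbon remote from the prenyloxy group, and the resulting aryl anion 22, whose charge sits on the carbon between the two oxygens, attacks the carbonate carbonyl of a further molecule of 19. The tetrahedral intermediate should expel aryloxide 21 in preference to methoxide, so the chain carrier is regenerated and the net change is insertion of the aryne into the aryl O–C(=O) bond, forming the ring A C6–O and C1–C(ester) bonds. The closest known reactions are fluoride-induced aryne insertions into acyl–nitrogen and acyl–carbon sigma bonds and three-component couplings of arynes with a nucleophile and carbon dioxide or a carbonyl electrophile; the difference here is an intermolecular, chain-propagating acyl transfer from a carbonate. No ring is closed and no stereocentre is formed. The regioselectivity needed is attack meta to the alkoxy group, which the inductive distortion of a 3-alkoxybenzyne secures, as established for 3-methoxybenzyne. The chemoselectivity needed is acylation of 22 before protonation, which the aprotic medium (THF in place of acetonitrile), the high carbonate concentration, the preformed initiator and the slow addition of 7 are meant to secure.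

Step 12
Reactants: 23 methyl 2-[2-{[(triisopropylsilyl)oxy]methyl}-4-methoxy-3-prenyl-6-(prenyloxy)phenoxy]-6-(prenyloxy)benzoate
Product: 24 methyl 2-[2-(hydroxymethyl)-4-methoxy-3-prenyl-6-(prenyloxy)phenoxy]-6-(prenyloxy)benzoate (CNP0500611.0)
Conditions: Bu4NF, AcOH, THF, 0 °C → rt
Reagents that add atoms: none
Why: Fluoride cleavage of a primary silyl ether, buffered with acetic acid so that the methyl ester and the prenyl ethers should remain intact.

**Compound list**

1 | 2-bromoresorcinol (2-bromobenzene-1,3-diol) | Oc1cccc(O)c1Br | starting material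
2 | prenyl bromide (1-bromo-3-methylbut-2-ene) | CC(C)=CCBr | starting material
3 | 2-bromo-3-(prenyloxy)phenol | CC(C)=CCOc1cccc(O)c1Br | intermediate
4 | [2-bromo-3-(prenyloxy)phenoxy]trimethylsilane | CC(C)=CCOc1cccc(O[Si](C)(C)C)c1Br | intermediate
5 | [2-(prenyloxy)-6-(trimethylsilyloxy)phenyl]lithium | CC(C)=CCOc1cccc(O[Si](C)(C)C)c1[Li] | intermediate (not isolated)
6 | lithium 3-(prenyloxy)-2-(trimethylsilyl)phenoxide | [Li+].[O-]c1cccc(OCC=C(C)C)c1[Si](C)(C)C | intermediate (not isolated)
7 | 3-(prenyloxy)-2-(trimethylsilyl)phenyl trifluoromethanesulfonate | CC(C)=CCOc1cccc(OS(=O)(=O)C(F)(F)F)c1[Si](C)(C)C | intermediate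
8 | 5-bromo-2-hydroxy-4-methoxybenzaldehyde | COc1cc(O)c(C=O)cc1Br | starting material
9 | 5-bromo-4-methoxy-2-(prenyloxy)benzaldehyde | COc1cc(OCC=C(C)C)c(C=O)cc1Br | intermediate
10 | tributyl(3-methylbut-2-en-1-yl)stannane | CCCC[Sn](CCCC)(CCCC)CC=C(C)C | starting material
11 | 4-methoxy-5-prenyl-2-(prenyloxy)benzaldehyde | COc1cc(OCC=C(C)C)c(C=O)cc1CC=C(C)C | intermediate
12 | 4-methoxy-5-prenyl-2-(prenyloxy)phenyl formate | COc1cc(OCC=C(C)C)c(OC=O)cc1CC=C(C)C | intermediate (not isolated)
13 | 4-methoxy-5-prenyl-2-(prenyloxy)phenol | COc1cc(OCC=C(C)C)c(O)cc1CC=C(C)C | intermediate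
14 | paraformaldehyde (written as formaldehyde) | C=O | starting material
15 | 2-hydroxy-5-methoxy-6-prenyl-3-(prenyloxy)benzaldehyde | COc1cc(OCC=C(C)C)c(O)c(C=O)c1CC=C(C)C | intermediate
16 | 2-(hydroxymethyl)-4-methoxy-3-prenyl-6-(prenyloxy)phenol | COc1cc(OCC=C(C)C)c(O)c(CO)c1CC=C(C)C | intermediate
17 | 2-{[(triisopropylsilyl)oxy]methyl}-4-methoxy-3-prenyl-6-(prenyloxy)phenol | COc1cc(OCC=C(C)C)c(O)c(CO[Si](C(C)C)(C(C)C)C(C)C)c1CC=C(C)C | intermediate
18 | methyl chloroformate | COC(=O)Cl | starting material
19 | methyl 2-{[(triisopropylsilyl)oxy]methyl}-4-methoxy-3-prenyl-6-(prenyloxy)phenyl carbonate | COC(=O)Oc1c(OCC=C(C)C)cc(OC)c(CC=C(C)C)c1CO[Si](C(C)C)(C(C)C)C(C)C | intermediate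
20 | 3-(prenyloxy)benzyne | CC(C)=CCOC1=CC=CC#C1 | intermediate (not isolated)
21 | potassium 2-{[(triisopropylsilyl)oxy]methyl}-4-methoxy-3-prenyl-6-(prenyloxy)phenoxide | [K+].[O-]c1c(OCC=C(C)C)cc(OC)c(CC=C(C)C)c1CO[Si](C(C)C)(C(C)C)C(C)C | intermediate (not isolated)
22 | potassium 2-(aryloxy)-6-(prenyloxy)phenyl anion (aryl = ring B of 21) | [K+].CC(C)=CCOc1cccc(Oc2c(OCC=C(C)C)cc(OC)c(CC=C(C)C)c2CO[Si](C(C)C)(C(C)C)C(C)C)[c-]1 | intermediate (not isolated)
23 | methyl 2-[2-{[(triisopropylsilyl)oxy]methyl}-4-methoxy-3-prenyl-6-(prenyloxy)phenoxy]-6-(prenyloxy)benzoate | COC(=O)c1c(OCC=C(C)C)cccc1Oc1c(OCC=C(C)C)cc(OC)c(CC=C(C)C)c1CO[Si](C(C)C)(C(C)C)C(C)C | intermediate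
24 | methyl 2-[2-(hydroxymethyl)-4-methoxy-3-prenyl-6-(prenyloxy)phenoxy]-6-(prenyloxy)benzoate | COC(=O)c1c(OCC=C(C)C)cccc1Oc1c(OCC=C(C)C)cc(OC)c(CC=C(C)C)c1CO | target

**Step count**

Total: 12 steps. Longest linear sequence: 9 steps (8 → 24, steps 4 to 12); the ring A branch (steps 1 to 3) joins at step 11.

**Steps most likely to fail**

1. Step 11 (proposed new method). The aryl anion 22 may be protonated, or may transfer a proton within the molecule, before it meets a carbonate, which would give O-arylation without the ester. The chain may also stop if fluoride adds to the aryne or if aryloxide 21 loses silanolate. Fallback with known chemistry, setting out from phenol 17: commercial 2-fluoro-6-hydroxybenzaldehyde F1 is O-alkylated with 2 (K2CO3, DMF) to 2-fluoro-6-(prenyloxy)benzaldehyde F2. Nucleophilic aromatic substitution of its fluoride by 17 (Cs2CO3, DMF, 90 °C), activated by the ortho-formyl group, should give 2-(ring B aryloxy)-6-(prenyloxy)benzaldehyde F3. Pinnick oxidation (NaClO2, NaH2PO4, large excess of 2-methyl-2-butene, t-BuOH/H2O) should give the benzoic acid F4, and methylation (MeI, K2CO3, DMF) returns to the route at 23.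

2. Step 6. Under the acid needed for the Dakin oxidation, methanol may add to the prenyl double bonds, the prenyl ether may be lost, or the electron-rich product phenol may be oxidised further. Fallback, setting out from 8, moves the oxidation to a stage that carries only monosubstituted alkenes. O-allylation (allyl bromide, K2CO3, DMF) gives 2-(allyloxy)-5-bromo-4-methoxybenzaldehyde F5, and Stille coupling with allyltributylstannane (Pd(PPh3)4, DMF) gives 5-allyl-2-(allyloxy)-4-methoxybenzaldehyde F6. Baeyer–Villiger oxidation with mCPBA (CH2Cl2, 0 °C), which should be faster than epoxidation of terminal alkenes, gives 5-allyl-2-(allyloxy)-4-methoxyphenyl formate F7, and K2CO3/MeOH frees 5-allyl-2-(allyloxy)-4-methoxyphenol F8. Cross-metathesis of both allyl groups with 2-methyl-2-butene (second-generation Grubbs catalyst, RuCl2(H2IMes)(PCy3)(=CHPh), 40 °C) returns to the route at 13.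

3. Step 5. Allylic transposition during transmetallation may deliver the 1,1-dimethylallyl (reverse prenyl) isomer, and zerovalent palladium may ionise the prenyl ether. Fallback, setting out from 9, transfers a symmetrical allyl group and builds the prenyl terminus afterwards. Stille coupling with allyltributylstannane (Pd(PPh3)4, DMF) gives 5-allyl-4-methoxy-2-(prenyloxy)benzaldehyde F9. Cross-metathesis with 2-methyl-2-butene (second-generation Grubbs catalyst, RuCl2(H2IMes)(PCy3)(=CHPh)) returns to the route at 11.

**Further compounds**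

F1 | step 11 | 2-fluoro-6-hydroxybenzaldehyde (bought) | O=Cc1c(O)cccc1F
F2 | step 11 | 2-fluoro-6-(prenyloxy)benzaldehyde | O=Cc1c(F)cccc1OCC=C(C)C
F3 | step 11 | 2-[2-{[(triisopropylsilyl)oxy]methyl}-4-methoxy-3-prenyl-6-(prenyloxy)phenoxy]-6-(prenyloxy)benzaldehyde | O=Cc1c(OCC=C(C)C)cccc1Oc1c(OCC=C(C)C)cc(OC)c(CC=C(C)C)c1CO[Si](C(C)C)(C(C)C)C(C)C
F4 | step 11 | 2-[2-{[(triisopropylsilyl)oxy]methyl}-4-methoxy-3-prenyl-6-(prenyloxy)phenoxy]-6-(prenyloxy)benzoic acid | OC(=O)c1c(OCC=C(C)C)cccc1Oc1c(OCC=C(C)C)cc(OC)c(CC=C(C)C)c1CO[Si](C(C)C)(C(C)C)C(C)C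
F5 | step 6 | 2-(allyloxy)-5-bromo-4-methoxybenzaldehyde | COc1cc(OCC=C)c(C=O)cc1Br
F6 | step 6 | 5-allyl-2-(allyloxy)-4-methoxybenzaldehyde | COc1cc(OCC=C)c(C=O)cc1CC=C
F7 | step 6 | 5-allyl-2-(allyloxy)-4-methoxyphenyl formate | COc1cc(OCC=C)c(OC=O)cc1CC=C
F8 | step 6 | 5-allyl-2-(allyloxy)-4-methoxyphenol | COc1cc(OCC=C)c(O)cc1CC=C
F9 | step 5 | 5-allyl-4-methoxy-2-(prenyloxy)benzaldehyde | COc1cc(OCC=C(C)C)c(C=O)cc1CC=C
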